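**Plan**

- Retrosynthesis: the O5–Si bond is cut first, then C4–C4a (ring B, acyl cation onto the enol ether carbon), then ring A at C6–C7, C4a–C5 and C7–C8. This leaves a 3-alkoxy-4-geranyl-4-methylcyclobutenone and a prenyl siloxyalkyne; the cyclobutenone goes back to geranyl(methyl)ketene, ethoxyacetylene and a 3-hydroxybutanoate.
- Forward: propanoic acid and geranyl bromide give the ketene and then the four-membered ring; the side chain is put on oxygen; the annulation closes ring A; C-acylation at C4a closes ring B; desilylation ends the route.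
- Enabling feature (chromanone numbering): ring A is a 6,6-disubstituted cyclohexa-2,4-dienone (C7=O, C5=C6, C4a=C8a) with oxygen on C5 and C8a and a quaternary C8 (methyl, geranyl). This is the pattern a vinylketene and an ynol ether give when the closing terminus has no hydrogen; O1 is the enol ether oxygen of the cyclobutenone.
- Stereochemistry: C2 (S) comes from tert-butyl (R)-3-hydroxybutanoate by Mitsunobu inversion. C8 arises in the six-electron closure without reliable bias, and the (2S,8R) diastereomer is isolated by HPLC once ring B is closed.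

Key step: step 7

Remark: step 7 is expected to give 18 together with a similar amount of its C8 epimer; the pair is carried through steps 8 and 9 and parted after step 9, and numbers 18–23 denote the (8R) series. Compounds 10 and 12 are taken as purchasable.

**Step 1**
Reactants: 1 propanoic acid; 2 geranyl bromide
Product: 4 (4E)-2,5,9-trimethyldeca-4,8-dienoic acid (racemic), via propanoate dianion 3 (not isolated)
Conditions: LiN(iPr)2 (2.1 equiv), THF, DMPU, 0 °C; then 2, 0 °C → rt; 1 M HCl work-up
Reagents that add atoms: none
Why: Alkylation of a carboxylic acid dianion, in which the α-carbon displaces the primary allylic bromide by SN2; the new centre is racemic and is erased in step 3.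

**Step 2**
Reactants: 4 (4E)-2,5,9-trimethyldeca-4,8-dienoic acid
Product: 5 (4E)-2,5,9-trimethyldeca-4,8-dienoyl chloride
Conditions: (COCl)2, DMF (cat.), CH2Cl2, 0 °C → rt; evaporate
Reagents that add atoms: oxalyl chloride, ClC(=O)C(=O)Cl
Why: Acid chloride formation through the catalytic chloroiminium species, run cold and short so that the trisubstituted alkenes are not hydrochlorinated.

**Step 3**
Reactants: 5 (4E)-2,5,9-trimethyldeca-4,8-dienoyl chloride; 6 ethoxyacetylene
Product: 8 4-[(2E)-3,7-dimethylocta-2,6-dien-1-yl]-3-ethoxy-4-methylcyclobut-2-en-1-one (racemic), via geranyl(methyl)ketene 7 (not isolated)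
Conditions: 6 (2 equiv), Et3N (1.5 equiv), MeCN, 0 °C → rt, slow addition of 5
Reagents that add atoms: none
Why: Dehydrochlorination gives the ketene, and its [2+2] cycloaddition with the ynol ether joins the ketene carbonyl carbon to the unsubstituted alkyne carbon, so only the 3-ethoxy-4,4-disubstituted cyclobutenone can form.

**Step 4**
Reactants: 8 3-ethoxy-4-geranyl-4-methylcyclobutenone
Product: 9 2-[(2E)-3,7-dimethylocta-2,6-dien-1-yl]-2-methylcyclobutane-1,3-dione (present largely as its enol)
Conditions: 1 M HCl, THF, 0 °C → rt; extract and use at once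
Reagents that add atoms: water, O
Why: Acid hydrolysis of the strained vinylogous ester (enol ether hydrolysis) frees a symmetric, strongly acidic 1,3-dione whose two carbonyls are equivalent, so later O-alkylation can give one constitution only.

**Step 5**
Reactants: 9 2-geranyl-2-methylcyclobutane-1,3-dione; 10 tert-butyl (R)-3-hydroxybutanoate
Product: 11 tert-butyl (3S)-3-({4-[(2E)-3,7-dimethylocta-2,6-dien-1-yl]-4-methyl-3-oxocyclobut-1-en-1-yl}oxy)butanoate (both epimers at ring C4)
Conditions: PPh3, DIAD, THF, 0 °C → rt
Reagents that add atoms: none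
Why: Mitsunobu O-alkylation of the acidic enol by SN2 with inversion turns the (R)-carbinol into the (S)-ether that becomes C2; the ring C4 centre is unresolved on purpose because step 7 makes it trigonal.

**Step 6**
Reactants: 12 ethyl 4-methylpent-3-enoate
Product: 14 triisopropyl[(5-methylhex-4-en-1-yn-1-yl)oxy]silane, via lithium ynolate 13 (not isolated)
Conditions: CH2Br2, lithium 2,2,6,6-tetramethylpiperidide (LiTMP), THF, –78 °C; add 12; LiN(SiMe3)2; n-BuLi, –78 °C → rt; iPr3SiCl, –78 °C → rt
Reagents that add atoms: dibromomethane, BrCBr; triisopropylsilyl chloride, CC(C)[Si](Cl)(C(C)C)C(C)C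
Why: Kowalski ester homologation, in which dibromomethyllithium adds to the ester, bromine–lithium exchange and 1,2-shift of the prenyl group give the ynolate, and the bulky chlorosilane traps it on oxygen.

**Step 7**
Reactants: 11 chiral 3-alkoxy-4-geranyl-4-methylcyclobutenone; 14 prenyl siloxyalkyne
Product: 18 tert-butyl (3S)-3-{[(6R)-6-[(2E)-3,7-dimethylocta-2,6-dien-1-yl]-6-methyl-4-(3-methylbut-2-en-1-yl)-5-oxo-3-(triisopropylsilyloxy)cyclohexa-1,3-dien-1-yl]oxy}butanoate, via vinylketene 15 (not isolated), via vinylcyclobutenone 16 (not isolated), via dienylketene 17 (not isolated)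
Conditions: 14 (1.5 equiv), toluene (0.5 M), 100 °C, sealed tube, argon
Reagents that add atoms: none
Why: Thermal conrotatory four-electron opening of 11 gives vinylketene 15 (O=C7=C4a–C8a(OR)=C8), whose ketene carbon C7 bonds to the prenyl-bearing, nucleophilic alkyne carbon (C6) while C4a bonds to the siloxy carbon (C5) in a [2+2] cycloaddition that gives 16. A second four-electron opening cleaves the C7–C4a bond of 16, and the (Z)-dienylketene 17 closes ring A by a thermal disrotatory six-electron electrocyclisation that re-forms C7–C8. The closest known reaction is the Danheiser benzannulation of cyclobutenones with siloxyalkynes in its cyclohexadienone-forming variant: C8 carries methyl and geranyl and no hydrogen, so the dienone cannot tautomerise to a phenol. C8 is created in the six-electron closure, where the only chiral element is the C2 centre of the O1 side chain, three bonds away; it should bias the sense of rotation only weakly, so 18 is expected together with its C8 epimer, while both C4 epimers of 11 converge because that centre is trigonal in 15. The step needs regioselectivity in the [2+2] event, which the polarity of ketene and ynol ether secures, and chemoselectivity over addition of the ketene to the geranyl and prenyl alkenes, which the far higher nucleophilicity of the siloxyalkyne, used in excess at high concentration, secures.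

**Step 8**
Reactants: 18 ring A dienone tert-butyl ester
Product: 20 (3S)-3-{[(6R)-6-geranyl-6-methyl-4-prenyl-5-oxo-3-(triisopropylsilyloxy)cyclohexa-1,3-dien-1-yl]oxy}butanoic acid, via trimethylsilyl ester 19 (not isolated)
Conditions: Me3SiOSO2CF3, 2,6-lutidine, CH2Cl2, 0 °C; pH 7 phosphate buffer work-up
Reagents that add atoms: none
Why: Silyl triflate-mediated cleavage of the tert-butyl ester (loss of 2-methylpropene) gives the silyl ester, which water hydrolyses on work-up; the cold, buffered, non-basic conditions should spare the silyl enol ether, the alkenes and the β-alkoxy acid, which base could cleave by elimination.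

**Step 9**
Reactants: 20 side-chain carboxylic acid
Product: 22 (2S,8R)-8-[(2E)-3,7-dimethylocta-2,6-dien-1-yl]-2,8-dimethyl-6-(3-methylbut-2-en-1-yl)-5-(triisopropylsilyloxy)-2,3-dihydro-4H-chromene-4,7(8H)-dione, via acid chloride 21 (not isolated)
Conditions: 1-chloro-N,N,2-trimethylprop-1-en-1-amine, CH2Cl2, 0 °C → rt; then AgOSO2CF3, 2,6-di-tert-butyl-4-methylpyridine, CH2Cl2, –78 → –20 °C; preparative HPLC (silica) to remove the C8 epimer
Reagents that add atoms: none
Why: Intramolecular Friedel–Crafts-type acylation of an enol ether, in which the acyl triflate formed from 21 and silver triflate attacks C4a, the β-carbon of the C8a enol ether, in a six-membered closure of ring B, and loss of the C4a proton to the hindered pyridine restores C4a=C8a; C2 is untouched and the two C8 epimers, now rigid bicycles, should be separable here.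

**Step 10**
Reactants: 22 silyl-protected chromanedione
Product: 23 (2S,8R)-8-[(2E)-3,7-dimethylocta-2,6-dien-1-yl]-5-hydroxy-2,8-dimethyl-6-(3-methylbut-2-en-1-yl)-2,3-dihydro-4H-chromene-4,7(8H)-dione (target)
Conditions: Bu4NF, AcOH, THF, 0 °C
Reagents that add atoms: none
Why: Fluoride-induced cleavage of the silyl enol ether frees the C5 enol, which is held by a hydrogen bond to the C4 ketone; the acetic acid buffer should prevent base-induced retro-oxa-Michael opening of ring B, which would endanger C2.

**Compound list**

1 | propanoic acid | CCC(=O)O | starting material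
2 | geranyl bromide, (2E)-1-bromo-3,7-dimethylocta-2,6-diene | CC(C)=CCC/C(C)=C/CBr | starting material
3 | dilithium prop-1-ene-1,1-diolate (propanoate dianion) | CC=C([O-])[O-].[Li+].[Li+] | intermediate (not isolated)
4 | (4E)-2,5,9-trimethyldeca-4,8-dienoic acid, racemic | CC(C)=CCC/C(C)=C/CC(C)C(=O)O | intermediate
5 | (4E)-2,5,9-trimethyldeca-4,8-dienoyl chloride, racemic | CC(C)=CCC/C(C)=C/CC(C)C(Cl)=O | intermediate
6 | ethoxyacetylene | C#COCC | starting material
7 | geranyl(methyl)ketene, (4E)-2,5,9-trimethyldeca-1,4,8-trien-1-one | CC(C)=CCC/C(C)=C/CC(C)=C=O | intermediate (not isolated)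
8 | 4-[(2E)-3,7-dimethylocta-2,6-dien-1-yl]-3-ethoxy-4-methylcyclobut-2-en-1-one, racemic | CC(C)=CCC/C(C)=C/CC1(C)C(=O)C=C1OCC | intermediate
9 | 2-[(2E)-3,7-dimethylocta-2,6-dien-1-yl]-2-methylcyclobutane-1,3-dione | CC(C)=CCC/C(C)=C/CC1(C)C(=O)CC1=O | intermediate
10 | tert-butyl (R)-3-hydroxybutanoate | CC(C)(C)OC(=O)C[C@@H](C)O | starting material
11 | tert-butyl (3S)-3-({4-[(2E)-3,7-dimethylocta-2,6-dien-1-yl]-4-methyl-3-oxocyclobut-1-en-1-yl}oxy)butanoate, ring C4 unspecified | CC(C)=CCC/C(C)=C/CC1(C)C(=O)C=C1O[C@@H](C)CC(=O)OC(C)(C)C | intermediate (precursor of the key step)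
12 | ethyl 4-methylpent-3-enoate | CCOC(=O)CC=C(C)C | starting material
13 | lithium 5-methylhex-4-en-1-yn-1-olate | [Li+].[O-]C#CCC=C(C)C | intermediate (not isolated)
14 | triisopropyl[(5-methylhex-4-en-1-yn-1-yl)oxy]silane | CC(C)=CCC#CO[Si](C(C)C)(C(C)C)C(C)C | intermediate
15 | vinylketene, tert-butyl (3S)-3-{[(6E)-4,7,11-trimethyl-1-oxododeca-1,3,6,10-tetraen-3-yl]oxy}butanoate, C3=C4 geometry mixed | CC(C)=CCC/C(C)=C/CC(C)=C(O[C@@H](C)CC(=O)OC(C)(C)C)C=C=O | intermediate (not isolated)
16 | vinylcyclobutenone, 2-prenyl-3-(triisopropylsilyloxy)cyclobut-2-en-1-one carrying on C4 the 1-alkoxy-2-methyl-2-geranylvinyl group (alkoxy = (S)-4-tert-butoxy-4-oxobutan-2-yloxy) | CC(C)=CCC/C(C)=C/CC(C)=C(O[C@@H](C)CC(=O)OC(C)(C)C)C1C(=O)C(CC=C(C)C)=C1O[Si](C(C)C)(C(C)C)C(C)C | intermediate (not isolated)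
17 | dienylketene, O=C7=C6(prenyl)–C5(OSi(iPr)3)=C4a(H)–C8a(OR)=C8(CH3)(geranyl), C6 and C8a cis on C5=C4a | CC(C)=CCC/C(C)=C/CC(C)=C(O[C@@H](C)CC(=O)OC(C)(C)C)/C=C(/O[Si](C(C)C)(C(C)C)C(C)C)C(CC=C(C)C)=C=O | intermediate (not isolated)
18 | tert-butyl (3S)-3-{[(6R)-6-[(2E)-3,7-dimethylocta-2,6-dien-1-yl]-6-methyl-4-(3-methylbut-2-en-1-yl)-5-oxo-3-(triisopropylsilyloxy)cyclohexa-1,3-dien-1-yl]oxy}butanoate | CC(C)=CCC/C(C)=C/C[C@@]1(C)C(=O)C(CC=C(C)C)=C(O[Si](C(C)C)(C(C)C)C(C)C)C=C1O[C@@H](C)CC(=O)OC(C)(C)C | intermediate (product of the key step)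
19 | trimethylsilyl ester corresponding to 18 | CC(C)=CCC/C(C)=C/C[C@@]1(C)C(=O)C(CC=C(C)C)=C(O[Si](C(C)C)(C(C)C)C(C)C)C=C1O[C@@H](C)CC(=O)O[Si](C)(C)C | intermediate (not isolated)
20 | (3S)-3-{[(6R)-6-geranyl-6-methyl-4-prenyl-5-oxo-3-(triisopropylsilyloxy)cyclohexa-1,3-dien-1-yl]oxy}butanoic acid | CC(C)=CCC/C(C)=C/C[C@@]1(C)C(=O)C(CC=C(C)C)=C(O[Si](C(C)C)(C(C)C)C(C)C)C=C1O[C@@H](C)CC(=O)O | intermediate
21 | acid chloride of 20 | CC(C)=CCC/C(C)=C/C[C@@]1(C)C(=O)C(CC=C(C)C)=C(O[Si](C(C)C)(C(C)C)C(C)C)C=C1O[C@@H](C)CC(=O)Cl | intermediate (not isolated)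
22 | (2S,8R)-8-[(2E)-3,7-dimethylocta-2,6-dien-1-yl]-2,8-dimethyl-6-(3-methylbut-2-en-1-yl)-5-(triisopropylsilyloxy)-2,3-dihydro-4H-chromene-4,7(8H)-dione | CC(C)=CCC/C(C)=C/C[C@@]1(C)C(=O)C(CC=C(C)C)=C(O[Si](C(C)C)(C(C)C)C(C)C)C2=C1O[C@@H](C)CC2=O | intermediate
23 | (2S,8R)-8-[(2E)-3,7-dimethylocta-2,6-dien-1-yl]-5-hydroxy-2,8-dimethyl-6-(3-methylbut-2-en-1-yl)-2,3-dihydro-4H-chromene-4,7(8H)-dione | CC(C)=CCC/C(C)=C/C[C@@]1(C)C(=O)C(CC=C(C)C)=C(O)C2=C1O[C@@H](C)CC2=O | target

**Count**

Total steps: 10. Longest linear sequence: 9 (steps 1–5 and 7–10); step 6 is the side branch.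

**Steps most likely to fail**

Step 9 (ring B closure). The C4a=C8a enol ether is conjugated through C5=C6 with the C7 carbonyl, so its attack on the acyl triflate may be too slow. The acid set free could then strip the silyl group from O5 or start cation–olefin cyclisation in the terpenoid chains. The fallback replaces electrophilic acylation by an organometallic ring closure; it sets out from 20 and returns at 22. Acid 20 is coupled with N,O-dimethylhydroxylamine (EDC·HCl, N-methylmorpholine, CH2Cl2) to give the Weinreb amide F1. N-Iodosuccinimide (MeCN, 0 °C, dark) should iodinate C4a, the only hydrogen-bearing nucleophilic ring carbon, to give the C4a iodide F2. Treatment with iPrMgCl·LiCl (THF, –78 → –20 °C) then brings about iodine–magnesium exchange, and the vinylmagnesium species attacks the tethered amide to give 22 after work-up; the C8 epimers are separated as in step 9.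

Step 7 (annulation). The donor-stabilised cyclobutenone may open only at temperatures where the geranyl group on C8 of the product begins [3,3] shifts to O7 or C4a with aromatisation, or where the vinylketene adds to the near geranyl double bond. The weak facial bias at C8 is inherent and is met by the separation after step 9. The fallback drives the openings with light instead of heat; it sets out from 11 and 14 and returns at 18. Irradiation of 11 with 14 in benzene at room temperature (about 300 nm, flow reactor) opens the cyclobutenone photochemically, and the vinylketene is trapped as 16, which can be isolated. Further irradiation or brief warming (60–70 °C) then opens 16, and 17 closes to 18 without more heat; no compound outside the list is made (F0).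

Step 5 (Mitsunobu etherification). The activated β-hydroxy ester may eliminate to tert-butyl crotonate, or the ambident dione anion may react at carbon. The fallback uses acid-catalysed addition–elimination with retention in place of SN2 with inversion; it sets out from 8 and returns at 11. Compound 8 is warmed (toluene, 50 °C, reduced pressure to strip ethanol) with tert-butyl (S)-3-hydroxybutanoate F3 and a catalytic amount of pyridinium p-toluenesulfonate. The alkoxy groups exchange at C3 of the vinylogous ester without touching the carbinol centre, so the (S)-alcohol gives 11 directly and step 4 is skipped.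

**Further compounds**

F1 | step 9 | (3S)-N-methoxy-N-methyl-3-{[(6R)-6-geranyl-6-methyl-4-prenyl-5-oxo-3-(triisopropylsilyloxy)cyclohexa-1,3-dien-1-yl]oxy}butanamide | CC(C)=CCC/C(C)=C/C[C@@]1(C)C(=O)C(CC=C(C)C)=C(O[Si](C(C)C)(C(C)C)C(C)C)C=C1O[C@@H](C)CC(=O)N(C)OC
F2 | step 9 | (3S)-3-{[(6R)-6-geranyl-2-iodo-6-methyl-4-prenyl-5-oxo-3-(triisopropylsilyloxy)cyclohexa-1,3-dien-1-yl]oxy}-N-methoxy-N-methylbutanamide | CC(C)=CCC/C(C)=C/C[C@@]1(C)C(=O)C(CC=C(C)C)=C(O[Si](C(C)C)(C(C)C)C(C)C)C(I)=C1O[C@@H](C)CC(=O)N(C)OC
F0 | step 7 | none | none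
F3 | step 5 | tert-butyl (S)-3-hydroxybutanoate | CC(C)(C)OC(=O)C[C@H](C)O
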